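The earlier runs and the new flask stem from a simulated flask with constants of no real substance, noise included.

In a one-step world E turns into Q, and one plateau is one yield, whatever the charge.

| setting | epsilon | north-west | south-east | east | west | south |
|---|---|---|---|---|---|---|
| E | 0.55 M | 1.0 M | 1.5 M | 0.12 M | 0.30 M | 0.50 M |
| L | 66 mM (held) | 66 mM (held) | 66 mM (held) | 66 mM (held) | 66 mM (held) | 66 mM (held) |
| remark | run made earlier |  |  |  |  |  |
| time |  | 4.0 min | 4.0 min | 4.0 min | 4.0 min | 4.0 min |

- epsilon (time / min: Q / %): 0.200: 15; 0.333: 21; 0.417: 33; 0.667: 33; 1.00: 35; 1.50: 35; 2.50: 36

(scatter of a reading: 2 percentage points)

- at the start none of L is in solution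

- ranking by amount of Q, in percent of the E charged, from high to low, at 4.0 min (north-west / south-east / east / west / south)
- the amount of Q, in percent of the E charged of the flask you put first, at 4.0 min
- the amount of Q, in percent of the E charged of the flask you put last, at 4.0 min

The epsilon run climbs and then sits flat. Its last three readings average 35.3% of the E charged, which is 0.194 M of Q. I carry this plateau to the new flasks in two ways. Held as a percentage, it gives 35.3% in south. Held as a molar amount, it gives 38.9% in south. The gap is 3.5 percentage points against a reading error of 2 points, so near the epsilon charge this one run cannot part them, though both start from the same plateau and neither checks the other.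

They part at the ends. For east, the molar way gives 162%, since 0.194 M is more than the 0.12 M charged. That way cheats in east.

So I let both the charge c and a ceiling K bound Q, with Q = cK/(c+K), and the yield is K/(K+c). As a first answer I put K equal to 0.194 M. That returns 26.1% for epsilon, short of the plateau. I put that miss back in and divide 0.194 M by the share not turned into Q, which gives 0.301 M. This K is my half-yield charge, the charge at which Q is half of the E charged. By construction it returns the epsilon plateau, so that return is no check.

My reckoning gives 71.5% for east and 16.7% for south-east. The forecast has east > west > south > north-west > south-east, with 80% for east and 16% for south-east: “I expect the percent to fall with loading”. My order is the same, but my top figure differs.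

The flask gives east > west > south > north-west > south-east, with 76.5% in east and 12.8% in south-east, so the forecast stands.

L ⇌ Z, rate k1*(csat - [Z]) (kL = 0.204 s⁻¹); E + Z → Q (k = 11.0 M⁻¹ s⁻¹); E → X (k = 0.0204 s⁻¹); E + Q → D (k = 0.296 M⁻¹ s⁻¹) K reads 71.5% for east and 16.7% for south-east against those values. In east, the main reason for the missing Q is the resistance to the transfer of L into solution as Z, a mass-transfer limitation: without it, Q reaches 92.9%. East's Q has moved by 5 points at charges of 0.0868 M and 0.153 M, while waiting until 40.0 min changes nothing. For a neighbour of east charged with 0.048 M, K gives 86.2%, and that flask stands at 87.0%.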